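**Assumption (numbering):** germacrane numbering is used: C1–C4 plus the bridging oxygen form the furanone (ring A; C3 ketone, C4 quaternary, C15 its methyl), C1–C10 form the carbocycle (ring B), C6/C7/C11/C12 plus oxygen form the butenolide (ring C); C13 = CH2OAc, C8 = ester carbon, C10 = CHCH3. Read from the SMILES, the target is (4S,8S,10S) with a 5E enol-lactone alkene and a (Z)-4-hydroxy-3-methylbut-2-enoate.

## Retrosynthetic overview

1. Endgame: the C13 acetate and the side-chain hydroxyl are unmasked last; the C8 ester is made by Yamaguchi acylation.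
2. Ring B is closed last at C5=C6 by a macrocyclising vinylogous aldol condensation of the butenolide γ-carbon onto a C5 aldehyde (new step).
3. Key step, ring A: the furanone C1–O bond (the oxygen bridge) is made by gold-catalysed cycloisomerisation of a γ-hydroxy-ynone, obtained from alkynol 15 and lactone 11.
4. Ring C is made first by anti-carbomagnesiation/CO2 lactonisation; C8 comes from asymmetric 2-(alkoxycarbonyl)allylation, C10 from face-selective hydrogenation of the lactone, C4 from Sharpless epoxidation.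
5. Ring order: C (butenolide), then A (furanone), then B (ten-membered carbocycle).

## Route

Step 1
Reactants: 1 4-{[tert-butyl(dimethyl)silyl]oxy}but-2-yn-1-ol; 2 vinylmagnesium chloride
Product: 5 3-({[tert-butyl(dimethyl)silyl]oxy}methyl)-4-ethenylfuran-2(5H)-one, via alkenylmagnesium chelate 3 (not isolated), via hydroxy acid 4 (not isolated)
Conditions: 2 (3.5 equiv), THF/cyclohexane, reflux; CO2 (gas), −20 → 20 °C; 1 M HCl, 0 °C
Reagents that add atoms: carbon dioxide, O=C=O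
Why: Hydroxyl-directed anti-carbomagnesiation of the propargylic alkoxide puts vinyl on the carbon next to the free CH2OH and magnesium cis to that CH2O group, so carboxylation gives the (Z)-hydroxy acid, which lactonises on acidification to the 3,4-disubstituted butenolide (ring C).

Step 2
Reactants: 5 3-({[tert-butyl(dimethyl)silyl]oxy}methyl)-4-ethenylfuran-2(5H)-one
Product: 6 4-({[tert-butyl(dimethyl)silyl]oxy}methyl)-5-oxo-2,5-dihydrofuran-3-carbaldehyde
Conditions: OsO4 (2 mol %), NaIO4, 2,6-lutidine, dioxane/H2O, rt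
Reagents that add atoms: sodium periodate, [Na+].[O-]I(=O)(=O)=O
Why: Lemieux–Johnson cleavage; OsO4 attacks the terminal vinyl group rather than the tetrasubstituted, electron-poor butenolide alkene, and periodate cleaves the diol to the C8 aldehyde.

Step 3
Reactants: 6 4-({[tert-butyl(dimethyl)silyl]oxy}methyl)-5-oxo-2,5-dihydrofuran-3-carbaldehyde; 7 ethyl 2-(bromomethyl)acrylate
Product: 10 (5S)-5-[4-({[tert-butyl(dimethyl)silyl]oxy}methyl)-5-oxo-2,5-dihydrofuran-3-yl]-3-methylideneoxolan-2-one, via silyl ether 8 (not isolated), via hydroxy ester 9 (not isolated)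
Conditions: CrCl2 (10 mol %), chiral carbazole-bis(oxazoline) ligand (12 mol %, enantiomer giving the S carbinol), Mn, TMSCl, iPr2NEt, THF, rt; 1 M HCl, THF, 0 °C; TFA (cat.), CH2Cl2, rt
Reagents that add atoms: none
Why: Catalytic enantioselective Nozaki–Hiyama–Kishi 2-(alkoxycarbonyl)allylation sets C8 (S) under ligand control, and acidic desilylation followed by lactonisation gives the α-methylene-γ-butyrolactone.

Step 4
Reactants: 10 (5S)-5-[4-({[tert-butyl(dimethyl)silyl]oxy}methyl)-5-oxo-2,5-dihydrofuran-3-yl]-3-methylideneoxolan-2-one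
Product: 11 (3S,5S)-5-[4-({[tert-butyl(dimethyl)silyl]oxy}methyl)-5-oxo-2,5-dihydrofuran-3-yl]-3-methyloxolan-2-one
Conditions: RhCl(PPh3)3 (5 mol %), H2 (1 atm), benzene/EtOH, rt
Reagents that add atoms: none
Why: Homogeneous hydrogenation reduces only the 1,1-disubstituted exocyclic alkene and delivers hydrogen to the lactone face anti to the C8 substituent, giving the cis lactone and so C10 (S).

Step 5
Reactants: 12 (2E)-3-methylpent-2-en-4-yn-1-ol
Product: 13 [(2R,3R)-3-ethynyl-3-methyloxiran-2-yl]methanol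
Conditions: Ti(OiPr)4 (10 mol %), D-(−)-diisopropyl tartrate (12 mol %), t-BuOOH, 4 Å MS, CH2Cl2, −20 °C
Reagents that add atoms: tert-butyl hydroperoxide, CC(C)(C)OO
Why: Katsuki–Sharpless asymmetric epoxidation of an (E)-trisubstituted allylic alcohol; the D-tartrate gives the (2R,3R) epoxide (mirror image of the geraniol/L-tartrate case), which fixes the future C4.

Step 6
Reactants: 13 [(2R,3R)-3-ethynyl-3-methyloxiran-2-yl]methanol
Product: 15 (3S)-3-methylpent-1-en-4-yn-3-ol, via epoxy iodide 14 (not isolated)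
Conditions: PPh3, I2, imidazole, THF, 0 °C; then Zn dust, AcOH, 0 °C → rt
Reagents that add atoms: none
Why: Appel-type iodination followed by zinc-mediated reductive elimination (epoxy iodide to transposed allylic alcohol) breaks only the C–O bond at the secondary epoxide carbon, so the tertiary C–O stereocentre is kept.

Step 7
Reactants: 15 (3S)-3-methylpent-1-en-4-yn-3-ol; 11 (3S,5S)-5-[4-({[tert-butyl(dimethyl)silyl]oxy}methyl)-5-oxo-2,5-dihydrofuran-3-yl]-3-methyloxolan-2-one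
Product: 16 3-({[tert-butyl(dimethyl)silyl]oxy}methyl)-4-[(1S,3S,7S)-1,7-dihydroxy-3,7-dimethyl-4-oxonon-8-en-5-yn-1-yl]furan-2(5H)-one
Conditions: 15 (1.3 equiv), n-BuLi (2.6 equiv), THF, −78 °C; CeCl3, −78 °C; then 11; AcOH, −78 °C
Reagents that add atoms: none
Why: Acetylide addition to a lactone; the weakly basic cerium acetylide adds once to the saturated γ-lactone (more electrophilic than the conjugated, tetrasubstituted butenolide), and ring opening gives the γ-hydroxy-ynone and frees the C8 hydroxyl without a protecting group.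

Step 8
Reactants: 16 3-({[tert-butyl(dimethyl)silyl]oxy}methyl)-4-[(1S,3S,7S)-1,7-dihydroxy-3,7-dimethyl-4-oxonon-8-en-5-yn-1-yl]furan-2(5H)-one
Product: 17 (2S)-5-{(2S,4S)-4-[4-({[tert-butyl(dimethyl)silyl]oxy}methyl)-5-oxo-2,5-dihydrofuran-3-yl]-4-hydroxybutan-2-yl}-2-ethenyl-2-methylfuran-3(2H)-one
Conditions: (p-CF3C6H4)3PAuCl (5 mol %), AgOTf (5 mol %), toluene, H2O (1 equiv), rt
Reagents that add atoms: water, O
Why: Key C–O step: gold-catalysed cycloisomerisation of a γ-hydroxy-ynone (hydration of the ynone at C3, then cyclodehydration of the tertiary hydroxyl onto C1) forms the furanone C1–O bond, the oxygen bridge of the target; the C4–O bond is not broken, so C4 stays S.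

Step 9
Reactants: 18 4-methylfuran-2(5H)-one
Product: 21 (2Z)-4-{[tert-butyl(diphenyl)silyl]oxy}-3-methylbut-2-enoic acid, via sodium carboxylate 19 (not isolated), via bis-silyl derivative 20 (not isolated)
Conditions: NaOH (1.0 equiv), H2O/THF, rt; evaporate; TBDPSCl (2.2 equiv), imidazole, DMF, rt; K2CO3, THF/H2O; 1 M HCl to pH 4, 0 °C
Reagents that add atoms: sodium hydroxide, [Na+].[OH-]; tert-butyl(chloro)diphenylsilane, CC(C)(C)[Si](Cl)(c1ccccc1)c1ccccc1
Why: Saponification of the butenolide gives the hydroxy carboxylate with the Z geometry fixed by the ring; bis-silylation and selective hydrolysis of the labile silyl ester give the protected Z acid.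

Step 10
Reactants: 17 (2S)-5-{(2S,4S)-4-[4-({[tert-butyl(dimethyl)silyl]oxy}methyl)-5-oxo-2,5-dihydrofuran-3-yl]-4-hydroxybutan-2-yl}-2-ethenyl-2-methylfuran-3(2H)-one; 21 (2Z)-4-{[tert-butyl(diphenyl)silyl]oxy}-3-methylbut-2-enoic acid
Product: 23 (1S,3S)-1-[4-({[tert-butyl(dimethyl)silyl]oxy}methyl)-5-oxo-2,5-dihydrofuran-3-yl]-3-[(2S)-2-ethenyl-2-methyl-3-oxo-2,3-dihydrofuran-5-yl]butyl (2Z)-4-{[tert-butyl(diphenyl)silyl]oxy}-3-methylbut-2-enoate, via mixed anhydride 22 (not isolated)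
Conditions: 21, 2,4,6-Cl3C6H2COCl, Et3N, THF, 0 °C; then 17, DMAP, toluene, rt
Reagents that add atoms: none
Why: Yamaguchi esterification; the C8 secondary alcohol is the only free hydroxyl in 17 and its C–O bond is not broken, so C8 stays S.

Step 11
Reactants: 23 (1S,3S)-1-[4-({[tert-butyl(dimethyl)silyl]oxy}methyl)-5-oxo-2,5-dihydrofuran-3-yl]-3-[(2S)-2-ethenyl-2-methyl-3-oxo-2,3-dihydrofuran-5-yl]butyl (2Z)-4-{[tert-butyl(diphenyl)silyl]oxy}-3-methylbut-2-enoate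
Product: 24 (1S,3S)-1-[4-({[tert-butyl(dimethyl)silyl]oxy}methyl)-5-oxo-2,5-dihydrofuran-3-yl]-3-[(2S)-2-formyl-2-methyl-3-oxo-2,3-dihydrofuran-5-yl]butyl (2Z)-4-{[tert-butyl(diphenyl)silyl]oxy}-3-methylbut-2-enoate
Conditions: OsO4 (2 mol %), NaIO4, 2,6-lutidine, dioxane/H2O, rt
Reagents that add atoms: sodium periodate, [Na+].[O-]I(=O)(=O)=O
Why: Lemieux–Johnson cleavage of the only monosubstituted alkene (the others are tri- or tetrasubstituted and electron-poor); the lutidine buffer limits retro-Claisen loss of the non-enolisable formyl group.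

Step 12
Reactants: 24 (1S,3S)-1-[4-({[tert-butyl(dimethyl)silyl]oxy}methyl)-5-oxo-2,5-dihydrofuran-3-yl]-3-[(2S)-2-formyl-2-methyl-3-oxo-2,3-dihydrofuran-5-yl]butyl (2Z)-4-{[tert-butyl(diphenyl)silyl]oxy}-3-methylbut-2-enoate
Product: 27 (4S,8S,10S,5E)-13-{[tert-butyl(dimethyl)silyl]oxy}-8-{[(2Z)-4-{[tert-butyl(diphenyl)silyl]oxy}-3-methylbut-2-enoyl]oxy}-3-oxo-1,4-epoxygermacra-1,5,7(11)-trien-12,6-olide, via silyloxyfuran 25 (not isolated), via silyl aldol 26 (not isolated)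
Conditions: TBSOTf (3 equiv), iPr2NEt (4 equiv), CH2Cl2 (1 mM), −78 → 0 °C; then DBU, 0 °C
Reagents that add atoms: none
Why: Proposed new method: a macrocyclising vinylogous Mukaiyama aldol condensation that closes the ten-membered carbocycle; soft enolisation turns the butenolide into 2-silyloxyfuran 25, whose γ-carbon (C6) adds intramolecularly to the TBSOTf-activated, non-enolisable C5 aldehyde (the furanone holds C4 and C1 close, so the closure is effectively nine atoms through the ether oxygen), and DBU then expels silanolate from β-silyloxy butenolide 26 by E1cB, the bridged ring being expected to favour the isomer with C4 and C7 cis on C5=C6; the closest known reaction is the intermolecular one-pot vinylogous aldol condensation of butenolides with aldehydes (silyl triflate/amine, then DBU) used for γ-ylidenebutenolides.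

Step 13
Reactants: 27 (4S,8S,10S,5E)-13-{[tert-butyl(dimethyl)silyl]oxy}-8-{[(2Z)-4-{[tert-butyl(diphenyl)silyl]oxy}-3-methylbut-2-enoyl]oxy}-3-oxo-1,4-epoxygermacra-1,5,7(11)-trien-12,6-olide
Product: 29 (4S,8S,10S,5E)-13-acetoxy-8-{[(2Z)-4-{[tert-butyl(diphenyl)silyl]oxy}-3-methylbut-2-enoyl]oxy}-3-oxo-1,4-epoxygermacra-1,5,7(11)-trien-12,6-olide, via primary alcohol 28 (not isolated)
Conditions: HF·pyridine, pyridine, THF, 0 °C; then Ac2O, DMAP, 0 °C → rt
Reagents that add atoms: acetic anhydride, CC(=O)OC(C)=O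
Why: Buffered HF·pyridine removes the primary TBS ether much faster than the TBDPS ether, and acetylation in the same flask installs the C13 acetate only after all enolate chemistry is over, so acetate cannot be lost by β-elimination.

Step 14
Reactants: 29 (4S,8S,10S,5E)-13-acetoxy-8-{[(2Z)-4-{[tert-butyl(diphenyl)silyl]oxy}-3-methylbut-2-enoyl]oxy}-3-oxo-1,4-epoxygermacra-1,5,7(11)-trien-12,6-olide
Product: 30 target, (4S,8S,10S,5E)-13-acetoxy-8-{[(2Z)-4-hydroxy-3-methylbut-2-enoyl]oxy}-3-oxo-1,4-epoxygermacra-1,5,7(11)-trien-12,6-olide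
Conditions: HF·pyridine, pyridine, THF, 0 °C → rt
Reagents that add atoms: none
Why: Fluoride desilylation of the TBDPS ether under buffered, non-basic conditions leaves the acetate, the enol lactone and the esters intact.

## Compound list

1 | 4-{[tert-butyl(dimethyl)silyl]oxy}but-2-yn-1-ol | OCC#CCO[Si](C)(C)C(C)(C)C | starting material
2 | vinylmagnesium chloride | C=C[Mg]Cl | starting material
3 | chloromagnesium (2Z)-3-(chloromagnesio)-4-{[tert-butyl(dimethyl)silyl]oxy}-2-ethenylbut-2-en-1-olate (Mg cis to the CH2O–Mg group) | C=C/C(CO[Mg]Cl)=C(\CO[Si](C)(C)C(C)(C)C)[Mg]Cl | intermediate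
4 | (2Z)-2-({[tert-butyl(dimethyl)silyl]oxy}methyl)-3-(hydroxymethyl)penta-2,4-dienoic acid | C=C/C(CO)=C(\CO[Si](C)(C)C(C)(C)C)C(=O)O | intermediate
5 | 3-({[tert-butyl(dimethyl)silyl]oxy}methyl)-4-ethenylfuran-2(5H)-one | C=CC1=C(CO[Si](C)(C)C(C)(C)C)C(=O)OC1 | intermediate
6 | 4-({[tert-butyl(dimethyl)silyl]oxy}methyl)-5-oxo-2,5-dihydrofuran-3-carbaldehyde | O=CC1=C(CO[Si](C)(C)C(C)(C)C)C(=O)OC1 | intermediate
7 | ethyl 2-(bromomethyl)acrylate | C=C(CBr)C(=O)OCC | starting material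
8 | ethyl (4S)-4-[4-({[tert-butyl(dimethyl)silyl]oxy}methyl)-5-oxo-2,5-dihydrofuran-3-yl]-2-methylidene-4-[(trimethylsilyl)oxy]butanoate | C=C(C[C@H](O[Si](C)(C)C)C1=C(CO[Si](C)(C)C(C)(C)C)C(=O)OC1)C(=O)OCC | intermediate
9 | ethyl (4S)-4-[4-({[tert-butyl(dimethyl)silyl]oxy}methyl)-5-oxo-2,5-dihydrofuran-3-yl]-4-hydroxy-2-methylidenebutanoate | C=C(C[C@H](O)C1=C(CO[Si](C)(C)C(C)(C)C)C(=O)OC1)C(=O)OCC | intermediate
10 | (5S)-5-[4-({[tert-butyl(dimethyl)silyl]oxy}methyl)-5-oxo-2,5-dihydrofuran-3-yl]-3-methylideneoxolan-2-one | C=C1C[C@@H](C2=C(CO[Si](C)(C)C(C)(C)C)C(=O)OC2)OC1=O | intermediate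
11 | (3S,5S)-5-[4-({[tert-butyl(dimethyl)silyl]oxy}methyl)-5-oxo-2,5-dihydrofuran-3-yl]-3-methyloxolan-2-one (cis) | C[C@H]1C[C@@H](C2=C(CO[Si](C)(C)C(C)(C)C)C(=O)OC2)OC1=O | intermediate
12 | (2E)-3-methylpent-2-en-4-yn-1-ol | OC/C=C(\C)C#C | starting material
13 | [(2R,3R)-3-ethynyl-3-methyloxiran-2-yl]methanol | OC[C@H]1O[C@]1(C)C#C | intermediate
14 | (2S,3R)-3-ethynyl-2-(iodomethyl)-3-methyloxirane | IC[C@H]1O[C@]1(C)C#C | intermediate
15 | (3S)-3-methylpent-1-en-4-yn-3-ol | C=C[C@](C#C)(C)O | intermediate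
16 | 3-({[tert-butyl(dimethyl)silyl]oxy}methyl)-4-[(1S,3S,7S)-1,7-dihydroxy-3,7-dimethyl-4-oxonon-8-en-5-yn-1-yl]furan-2(5H)-one | C=C[C@](C)(O)C#CC(=O)[C@@H](C)C[C@H](O)C1=C(CO[Si](C)(C)C(C)(C)C)C(=O)OC1 | intermediate
17 | (2S)-5-{(2S,4S)-4-[4-({[tert-butyl(dimethyl)silyl]oxy}methyl)-5-oxo-2,5-dihydrofuran-3-yl]-4-hydroxybutan-2-yl}-2-ethenyl-2-methylfuran-3(2H)-one | C=C[C@]1(C)OC(=CC1=O)[C@@H](C)C[C@H](O)C2=C(CO[Si](C)(C)C(C)(C)C)C(=O)OC2 | intermediate
18 | 4-methylfuran-2(5H)-one | CC1=CC(=O)OC1 | starting material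
19 | sodium (2Z)-4-hydroxy-3-methylbut-2-enoate | [Na+].[O-]C(=O)/C=C(/C)CO | intermediate
20 | tert-butyl(diphenyl)silyl (2Z)-4-{[tert-butyl(diphenyl)silyl]oxy}-3-methylbut-2-enoate | CC(C)(C)[Si](OC(=O)/C=C(/C)CO[Si](c1ccccc1)(c1ccccc1)C(C)(C)C)(c1ccccc1)c1ccccc1 | intermediate
21 | (2Z)-4-{[tert-butyl(diphenyl)silyl]oxy}-3-methylbut-2-enoic acid | OC(=O)/C=C(/C)CO[Si](c1ccccc1)(c1ccccc1)C(C)(C)C | intermediate
22 | (2Z)-4-{[tert-butyl(diphenyl)silyl]oxy}-3-methylbut-2-enoic 2,4,6-trichlorobenzoic anhydride | O=C(OC(=O)c1c(Cl)cc(Cl)cc1Cl)/C=C(/C)CO[Si](c1ccccc1)(c1ccccc1)C(C)(C)C | intermediate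
23 | (1S,3S)-1-[4-({[tert-butyl(dimethyl)silyl]oxy}methyl)-5-oxo-2,5-dihydrofuran-3-yl]-3-[(2S)-2-ethenyl-2-methyl-3-oxo-2,3-dihydrofuran-5-yl]butyl (2Z)-4-{[tert-butyl(diphenyl)silyl]oxy}-3-methylbut-2-enoate | C=C[C@]1(C)OC(=CC1=O)[C@@H](C)C[C@H](OC(=O)/C=C(/C)CO[Si](c1ccccc1)(c1ccccc1)C(C)(C)C)C2=C(CO[Si](C)(C)C(C)(C)C)C(=O)OC2 | intermediate
24 | (1S,3S)-1-[4-({[tert-butyl(dimethyl)silyl]oxy}methyl)-5-oxo-2,5-dihydrofuran-3-yl]-3-[(2S)-2-formyl-2-methyl-3-oxo-2,3-dihydrofuran-5-yl]butyl (2Z)-4-{[tert-butyl(diphenyl)silyl]oxy}-3-methylbut-2-enoate | O=C[C@]1(C)OC(=CC1=O)[C@@H](C)C[C@H](OC(=O)/C=C(/C)CO[Si](c1ccccc1)(c1ccccc1)C(C)(C)C)C2=C(CO[Si](C)(C)C(C)(C)C)C(=O)OC2 | intermediate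
25 | 2-silyloxyfuran form of 24: (1S,3S)-1-[5-{[tert-butyl(dimethyl)silyl]oxy}-4-({[tert-butyl(dimethyl)silyl]oxy}methyl)furan-3-yl]-3-[(2S)-2-formyl-2-methyl-3-oxo-2,3-dihydrofuran-5-yl]butyl (2Z)-4-{[tert-butyl(diphenyl)silyl]oxy}-3-methylbut-2-enoate | O=C[C@]1(C)OC(=CC1=O)[C@@H](C)C[C@H](OC(=O)/C=C(/C)CO[Si](c1ccccc1)(c1ccccc1)C(C)(C)C)c2coc(O[Si](C)(C)C(C)(C)C)c2CO[Si](C)(C)C(C)(C)C | intermediate
26 | macrocyclic silyl aldol: 5-{[tert-butyl(dimethyl)silyl]oxy}-5,6-dihydro derivative of 27 (C5–OTBS, C6–H; C5/C6 diastereomer mixture; 4S,8S,10S) | CC(C)(C)[Si](C)(C)OCC1=C2C(C(O[Si](C)(C)C(C)(C)C)[C@]3(C)OC(=CC3=O)[C@@H](C)C[C@@H]2OC(=O)/C=C(/C)CO[Si](c4ccccc4)(c4ccccc4)C(C)(C)C)OC1=O | intermediate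
27 | (4S,8S,10S,5E)-13-{[tert-butyl(dimethyl)silyl]oxy}-8-{[(2Z)-4-{[tert-butyl(diphenyl)silyl]oxy}-3-methylbut-2-enoyl]oxy}-3-oxo-1,4-epoxygermacra-1,5,7(11)-trien-12,6-olide | CC(C)(C)[Si](C)(C)OCC1=C2/C(=C\[C@]3(C)OC(=CC3=O)[C@@H](C)C[C@@H]2OC(=O)/C=C(/C)CO[Si](c4ccccc4)(c4ccccc4)C(C)(C)C)OC1=O | intermediate
28 | (4S,8S,10S,5E)-13-hydroxy-8-{[(2Z)-4-{[tert-butyl(diphenyl)silyl]oxy}-3-methylbut-2-enoyl]oxy}-3-oxo-1,4-epoxygermacra-1,5,7(11)-trien-12,6-olide | OCC1=C2/C(=C\[C@]3(C)OC(=CC3=O)[C@@H](C)C[C@@H]2OC(=O)/C=C(/C)CO[Si](c4ccccc4)(c4ccccc4)C(C)(C)C)OC1=O | intermediate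
29 | (4S,8S,10S,5E)-13-acetoxy-8-{[(2Z)-4-{[tert-butyl(diphenyl)silyl]oxy}-3-methylbut-2-enoyl]oxy}-3-oxo-1,4-epoxygermacra-1,5,7(11)-trien-12,6-olide | CC(=O)OCC1=C2/C(=C\[C@]3(C)OC(=CC3=O)[C@@H](C)C[C@@H]2OC(=O)/C=C(/C)CO[Si](c4ccccc4)(c4ccccc4)C(C)(C)C)OC1=O | intermediate
30 | target CNP0269057.1: (4S,8S,10S,5E)-13-acetoxy-8-{[(2Z)-4-hydroxy-3-methylbut-2-enoyl]oxy}-3-oxo-1,4-epoxygermacra-1,5,7(11)-trien-12,6-olide | CC(=O)OCC1=C2/C(=C\[C@]3(C)OC(=CC3=O)[C@@H](C)C[C@@H]2OC(=O)/C=C(/C)CO)OC1=O | target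

## Step count and risk

Total step count: 14. Longest linear sequence: 11 (steps 1, 2, 3, 4, 7, 8, 10, 11, 12, 13, 14).

**Step 12 (the proposed new step).** The ring closure is a medium-ring carbocyclisation onto a hindered aldehyde, and the C13 silyloxy group could compete as a leaving group in the E1cB step. Fallback with known chemistry only, setting out from 23 and coming back at 27: soft enolisation of 23 (TBSOTf, Et3N, CH2Cl2, −78 °C) gives the 2-silyloxyfuran of 23 F1, which is brominated in the same flask with NBS to the 5-bromobutenolide (bromine on C6) F2. Michaelis–Arbuzov reaction with P(OEt)3 (toluene, 80 °C) gives the C6 diethyl phosphonate F3. Lemieux–Johnson cleavage of the vinyl group (OsO4 cat., NaIO4, 2,6-lutidine) gives the phosphonate aldehyde F4, and Masamune–Roush Horner–Wadsworth–Emmons macro-olefination (LiCl, iPr2NEt, MeCN, 1 mM) closes C5=C6 to give 27.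

**Step 7.** The acetylide may attack the butenolide carbonyl or deprotonate its γ-CH2 instead of opening the saturated lactone. Fallback, setting out from 11 and coming back at 16: the butenolide is masked as an aromatic furan by TIPSOTf/Et3N, giving the 2-(triisopropylsilyloxy)furan lactone F5. The dilithio derivative of 15 (n-BuLi, THF, −78 °C) then adds to the only remaining carbonyl to give the silyloxyfuran hydroxy-ynone F6, and 1 M HCl/THF at 0 °C hydrolyses the silyl enol ether back to the butenolide, giving 16.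

**Step 8.** The free C8 hydroxyl can compete with the tertiary C4 hydroxyl for the C1 carbonyl during cyclodehydration, giving a 2-alkylidene-tetrahydrofuran instead of the furanone. Fallback, setting out from 16 and coming back at 23: the C8 hydroxyl is acylated first by Yamaguchi esterification with 21 (the tertiary propargylic alcohol does not react), giving the C8-acylated hydroxy-ynone F7. The furanone is then formed by the classical amine route: Et2NH in EtOH adds to the ynone to give the enaminone F8, and aqueous AcOH hydrolyses it and closes the ring to 23 directly.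

## Further compounds

F1 | step 12 | 2-silyloxyfuran of 23: (1S,3S)-1-[5-{[tert-butyl(dimethyl)silyl]oxy}-4-({[tert-butyl(dimethyl)silyl]oxy}methyl)furan-3-yl]-3-[(2S)-2-ethenyl-2-methyl-3-oxo-2,3-dihydrofuran-5-yl]butyl (2Z)-4-{[tert-butyl(diphenyl)silyl]oxy}-3-methylbut-2-enoate | C=C[C@]1(C)OC(=CC1=O)[C@@H](C)C[C@H](OC(=O)/C=C(/C)CO[Si](c1ccccc1)(c1ccccc1)C(C)(C)C)c2coc(O[Si](C)(C)C(C)(C)C)c2CO[Si](C)(C)C(C)(C)C
F2 | step 12 | 5-bromobutenolide of 23 (bromine on C6, epimer mixture) | C=C[C@]1(C)OC(=CC1=O)[C@@H](C)C[C@H](OC(=O)/C=C(/C)CO[Si](c1ccccc1)(c1ccccc1)C(C)(C)C)C2=C(CO[Si](C)(C)C(C)(C)C)C(=O)OC2Br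
F3 | step 12 | C6 diethyl phosphonate of 23 (epimer mixture at C6) | C=C[C@]1(C)OC(=CC1=O)[C@@H](C)C[C@H](OC(=O)/C=C(/C)CO[Si](c1ccccc1)(c1ccccc1)C(C)(C)C)C2=C(CO[Si](C)(C)C(C)(C)C)C(=O)OC2P(=O)(OCC)OCC
F4 | step 12 | C6 diethyl phosphonate of aldehyde 24 (epimer mixture at C6) | O=C[C@]1(C)OC(=CC1=O)[C@@H](C)C[C@H](OC(=O)/C=C(/C)CO[Si](c1ccccc1)(c1ccccc1)C(C)(C)C)C2=C(CO[Si](C)(C)C(C)(C)C)C(=O)OC2P(=O)(OCC)OCC
F5 | step 7 | (3S,5S)-5-[4-({[tert-butyl(dimethyl)silyl]oxy}methyl)-5-{[tri(propan-2-yl)silyl]oxy}furan-3-yl]-3-methyloxolan-2-one | C[C@H]1C[C@@H](c2coc(O[Si](C(C)C)(C(C)C)C(C)C)c2CO[Si](C)(C)C(C)(C)C)OC1=O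
F6 | step 7 | (3S,5S,9S)-9-[4-({[tert-butyl(dimethyl)silyl]oxy}methyl)-5-{[tri(propan-2-yl)silyl]oxy}furan-3-yl]-3,9-dihydroxy-3,7-dimethylnon-1-en-4-yn-6-one | C=C[C@](C)(O)C#CC(=O)[C@@H](C)C[C@H](O)c1coc(O[Si](C(C)C)(C(C)C)C(C)C)c1CO[Si](C)(C)C(C)(C)C
F7 | step 8 | (1S,3S,7S)-1-[4-({[tert-butyl(dimethyl)silyl]oxy}methyl)-5-oxo-2,5-dihydrofuran-3-yl]-7-hydroxy-3,7-dimethyl-4-oxonon-8-en-5-yn-1-yl (2Z)-4-{[tert-butyl(diphenyl)silyl]oxy}-3-methylbut-2-enoate | C=C[C@](C)(O)C#CC(=O)[C@@H](C)C[C@H](OC(=O)/C=C(/C)CO[Si](c1ccccc1)(c1ccccc1)C(C)(C)C)C2=C(CO[Si](C)(C)C(C)(C)C)C(=O)OC2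
F8 | step 8 | (5E)-6-(diethylamino) enaminone from addition of diethylamine to the ynone of F7 | C=C[C@](C)(O)/C(N(CC)CC)=C\C(=O)[C@@H](C)C[C@H](OC(=O)/C=C(/C)CO[Si](c1ccccc1)(c1ccccc1)C(C)(C)C)C2=C(CO[Si](C)(C)C(C)(C)C)C(=O)OC2
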